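The dihydropyranone ring (chroman-4-one numbering: O1–C2–C3–C4(=O)–C4a=C8a) is disconnected at O1–C8a and C4–C4a. Its O1–C2(Me)–C3(Me)–C4(=O) segment is recognised as a trans-3,4-dimethyl β-lactone, bought as (R)-β-butyrolactone and methylated; the C4a–C8a edge is an ortho-fluoroaryllithium. In one operation the aryllithium opens the lactone at its acyl carbon and the released alkoxide displaces the ortho fluoride, so the four-membered ring grows by two carbons into the chromanone with both stereocentres intact. Rhodium-catalysed phenyl addition to a fused coumarin, Negishi lavandulylation and a ligand-controlled dearomative prenylation complete the target.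

Key step: step 4

Assumption: the sense of induction of the chiral ligand in step 8 is assigned by analogy with simpler coumarins; the ligand antipode would be used if the opposite face were delivered. In step 15 the sense is to be established on the first run (tricyclic compounds carry pyrano[2,3-f]chromene numbering).

Step 1
Reactants: 1 (R)-4-methyloxetan-2-one, (R)-β-butyrolactone
Product: 3 (3R,4R)-3,4-dimethyloxetan-2-one
Conditions: LiN(iPr)2, THF, −78 °C; MeI, −78 → −40 °C
Reagents that add atoms: 2 iodomethane, CI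
Why: α-Alkylation of the β-lactone lithium enolate (which resists β-elimination for stereoelectronic reasons) should place the new methyl trans to the C-4 methyl by 1,2-induction, so the bought (R) centre sets C-3 as (R).

Step 2
Reactants: 4 5-fluorobenzene-1,3-diol
Product: 6 1-fluoro-3,5-di(propan-2-yloxy)benzene
Conditions: K2CO3, DMF, 60 °C
Reagents that add atoms: 5 2-bromopropane, CC(C)Br
Why: Williamson etherification of both phenols should give isopropyl ethers that survive organolithium chemistry and are later cleaved by BCl3.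

Step 3
Reactants: 6 1-fluoro-3,5-di(propan-2-yloxy)benzene
Product: 8 2-bromo-1-fluoro-3,5-di(propan-2-yloxy)benzene
Conditions: NBS, MeCN, 0 °C
Reagents that add atoms: 7 N-bromosuccinimide, O=C1CCC(=O)N1Br
Why: Electrophilic aromatic bromination should take the position ortho to one alkoxy group, para to the other and next to fluorine, because the site between the two isopropoxy groups is the more hindered.

Step 4
Reactants: 8 2-bromo-1-fluoro-3,5-di(propan-2-yloxy)benzene; 3 (3R,4R)-3,4-dimethyloxetan-2-one
Product: 11 (2R,3R)-2,3-dimethyl-5,7-di(propan-2-yloxy)chroman-4-one, via aryllithium 9 (not isolated), via lithium keto-alkoxide 10 (not isolated)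
Conditions: n-BuLi, THF, −78 °C; cannulated into 3, THF, −78 °C; DMPU, −78 → 25 °C; aq. NH4Cl
Reagents that add atoms: none
Why: Bromine–lithium exchange gives aryllithium 9, which attacks the strained lactone carbonyl of 3 (acyl–oxygen cleavage) to release keto-alkoxide 10, and on warming in DMPU the alkoxide displaces the fluoride ortho to the new ketone, so the C4a–C8a aryl edge is inserted into the acyl–oxygen bond and the oxetanone is expanded by two atoms to the six-membered ring. The closest known reaction types are the acyl substitution of β-lactones by organolithium reagents and the SNAr closure of ortho-fluoroaryl β-hydroxy ketones to chroman-4-ones. The one ring formed closes by 6-endo-trig addition–elimination of the alkoxide at the fluorine-bearing carbon, which is vinylogous to the ketone. No stereocentre is created: C-2 and C-3 are the lactone carbons C-4 and C-3, no bond to either is broken, and the trans arrangement is also the thermodynamic one should C-3 enolise. The step needs acyl rather than alkyl C–O attack, single addition, and substitution ahead of retro-aldol cleavage or aryne formation; these are secured by the hard nucleophile and the secondary C-4 of the lactone, by the doubly ortho-substituted ketone together with inverse addition at −78 °C, and by a fluoride activated by the ortho acyl group and two meta alkoxy groups.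

Step 5
Reactants: 11 (2R,3R)-2,3-dimethyl-5,7-di(propan-2-yloxy)chroman-4-one
Product: 12 (2R,3R)-5-hydroxy-2,3-dimethyl-7-(propan-2-yloxy)chroman-4-one
Conditions: BCl3 (1.1 equiv), CH2Cl2, −78 °C; aq. NaHCO3
Reagents that add atoms: none
Why: Chelation-directed Lewis-acid dealkylation should cleave only the isopropyl ether peri to the C-4 carbonyl, leaving the C-7 ether and both stereocentres untouched.

Step 6
Reactants: 12 (2R,3R)-5-hydroxy-2,3-dimethyl-7-(propan-2-yloxy)chroman-4-one
Product: 14 (8R,9R)-8,9-dimethyl-5-(propan-2-yloxy)-8,9-dihydro-2H,10H-pyrano[2,3-f]chromene-2,10-dione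
Conditions: Pd(OAc)2 (5 mol%), NaOAc, HCO2H, 25 °C
Reagents that add atoms: 13 ethyl propiolate, C#CC(=O)OCC
Why: Palladium-catalysed hydroarylation and lactonisation of the phenol with the alkynoate (a Pechmann-type coumarin annulation) should engage the only free carbon ortho to the C-5 hydroxyl and close the pyranone onto that oxygen.

Step 7
Reactants: 14 (8R,9R)-8,9-dimethyl-5-(propan-2-yloxy)-8,9-dihydro-2H,10H-pyrano[2,3-f]chromene-2,10-dione
Product: 15 (8R,9R)-5-hydroxy-8,9-dimethyl-8,9-dihydro-2H,10H-pyrano[2,3-f]chromene-2,10-dione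
Conditions: BCl3 (3 equiv), CH2Cl2, 0 °C; aq. NaHCO3
Reagents that add atoms: none
Why: Lewis-acid cleavage of the remaining aryl isopropyl ether should free the phenol without reducing the coumarin double bond, which a hydrogenolytic deprotection would endanger.

Step 8
Reactants: 15 (8R,9R)-5-hydroxy-8,9-dimethyl-8,9-dihydro-2H,10H-pyrano[2,3-f]chromene-2,10-dione
Product: 17 (4S,8R,9R)-5-hydroxy-8,9-dimethyl-4-phenyl-3,4,8,9-tetrahydro-2H,10H-pyrano[2,3-f]chromene-2,10-dione
Conditions: Rh(acac)(C2H4)2 (3 mol%), (S)-SEGPHOS, dioxane/H2O 10:1, 60 °C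
Reagents that add atoms: 16 phenylboronic acid, OB(O)c1ccccc1
Why: Hayashi–Miyaura rhodium-catalysed asymmetric 1,4-addition of the phenyl group to the coumarin should set C-4 as (S) under ligand control, the remote chromanone centres having no say.

Step 9
Reactants: 17 (4S,8R,9R)-5-hydroxy-8,9-dimethyl-4-phenyl-3,4,8,9-tetrahydro-2H,10H-pyrano[2,3-f]chromene-2,10-dione
Product: 19 (4S,8R,9R)-5-hydroxy-6-iodo-8,9-dimethyl-4-phenyl-3,4,8,9-tetrahydro-2H,10H-pyrano[2,3-f]chromene-2,10-dione
Conditions: NIS, MeCN, 0 °C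
Reagents that add atoms: 18 N-iodosuccinimide, O=C1CCC(=O)N1I
Why: Electrophilic aromatic iodination should take the single remaining C–H of the oxygenated ring, ortho to the free phenol.

Step 10
Reactants: 20 (S)-4-benzyloxazolidin-2-one
Product: 22 (S)-4-benzyl-3-(3-methylbut-2-enoyl)oxazolidin-2-one
Conditions: n-BuLi, THF, −78 °C; then acid chloride, −78 → 0 °C
Reagents that add atoms: 21 3-methylbut-2-enoyl chloride, CC(C)=CC(=O)Cl
Why: N-Acylation of the lithiated Evans oxazolidinone with the acid chloride is a standard, clean reaction.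

Step 11
Reactants: 22 (S)-4-benzyl-3-(3-methylbut-2-enoyl)oxazolidin-2-one
Product: 24 (S)-4-benzyl-3-[(2S)-5-methyl-2-(prop-1-en-2-yl)hex-4-enoyl]oxazolidin-2-one
Conditions: NaN(SiMe3)2, THF, −78 °C; prenyl bromide, −78 → −40 °C
Reagents that add atoms: 23 1-bromo-3-methylbut-2-ene (prenyl bromide), CC(C)=CCBr
Why: Evans alkylation of the chelated Z-dienolate (γ-deprotonation, α-alkylation with deconjugation) should occur on the face away from the benzyl group of the auxiliary and so set the (2S) centre.

Step 12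
Reactants: 24 (S)-4-benzyl-3-[(2S)-5-methyl-2-(prop-1-en-2-yl)hex-4-enoyl]oxazolidin-2-one
Product: 25 (2S)-5-methyl-2-(prop-1-en-2-yl)hex-4-en-1-ol, (S)-lavandulol
Conditions: LiBH4, Et2O, MeOH (1 equiv), 0 °C
Reagents that add atoms: none
Why: Reductive cleavage of the N-acyl oxazolidinone should give the primary alcohol without epimerising the α-centre and returns the auxiliary.

Step 13
Reactants: 25 (2S)-5-methyl-2-(prop-1-en-2-yl)hex-4-en-1-ol
Product: 27 (3S)-3-(iodomethyl)-2,6-dimethylhepta-1,5-diene, (S)-lavandulyl iodide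
Conditions: PPh3, imidazole, CH2Cl2, 0 → 25 °C
Reagents that add atoms: 26 iodine, II
Why: Appel-type iodination of the primary alcohol breaks no bond at the stereocentre.

Step 14
Reactants: 27 (3S)-3-(iodomethyl)-2,6-dimethylhepta-1,5-diene; 19 (4S,8R,9R)-5-hydroxy-6-iodo-8,9-dimethyl-4-phenyl-3,4,8,9-tetrahydro-2H,10H-pyrano[2,3-f]chromene-2,10-dione
Product: 29 (4S,8R,9R)-5-hydroxy-8,9-dimethyl-6-[(2R)-5-methyl-2-(prop-1-en-2-yl)hex-4-en-1-yl]-4-phenyl-3,4,8,9-tetrahydro-2H,10H-pyrano[2,3-f]chromene-2,10-dione, via lavandulylzinc iodide 28 (not isolated)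
Conditions: Zn dust, LiCl, THF, 40 °C; then slow addition to 19, Pd(OAc)2 (2 mol%), SPhos (4 mol%), THF, 25 °C
Reagents that add atoms: none
Why: Negishi sp2–sp3 cross-coupling with a biarylphosphine ligand should tolerate the free phenol and suppress β-hydride elimination, and the β-stereocentre of the alkylzinc is untouched (its descriptor changes from S to R only because the CIP priorities change).

Step 15
Reactants: 29 (4S,8R,9R)-5-hydroxy-8,9-dimethyl-6-[(2R)-5-methyl-2-(prop-1-en-2-yl)hex-4-en-1-yl]-4-phenyl-3,4,8,9-tetrahydro-2H,10H-pyrano[2,3-f]chromene-2,10-dione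
Product: 33 (3S)-3-[(2R,3R,8S)-5-hydroxy-2,3-dimethyl-8-[(2R)-5-methyl-2-(prop-1-en-2-yl)hex-4-en-1-yl]-8-(3-methylbut-2-en-1-yl)-4,7-dioxo-2,3,7,8-tetrahydro-4H-chromen-6-yl]-3-phenylpropanoic acid (target, CNP0150579.1), via prenylated dienone lactone 32 (not isolated)
Conditions: Pd2(dba)3 (tris(dibenzylideneacetone)dipalladium, 2.5 mol%), DACH-phenyl Trost ligand (7.5 mol%, enantiomer giving 6S in 32), Cs2CO3, THF, 0 → 25 °C; then LiOH, THF/H2O, 0 °C; 1 M HCl
Reagents that add atoms: 30 3-methylbut-2-en-1-yl acetate (prenyl acetate), CC(C)=CCOC(C)=O; 31 lithium hydroxide, [Li+].[OH-]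
Why: Tsuji–Trost allylic alkylation of the cesium phenoxide at its lavandulyl-bearing ortho carbon (the other ortho carbon and the para carbon are ring-fusion atoms) by the unsubstituted terminus of the π-prenyl palladium complex should dearomatise the ring and create the quaternary (S) centre under control of the chiral ligand, after which hydroxide opens the enol lactone to the enolised triketone acid.

Compound list
1 | (R)-4-methyloxetan-2-one, (R)-β-butyrolactone | C[C@@H]1CC(=O)O1 | starting material
2 | iodomethane | CI | starting material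
3 | (3R,4R)-3,4-dimethyloxetan-2-one | C[C@H]1OC(=O)[C@@H]1C | intermediate
4 | 5-fluorobenzene-1,3-diol | Oc1cc(O)cc(F)c1 | starting material
5 | 2-bromopropane | CC(C)Br | starting material
6 | 1-fluoro-3,5-di(propan-2-yloxy)benzene | Fc1cc(OC(C)C)cc(OC(C)C)c1 | intermediate
7 | N-bromosuccinimide | O=C1CCC(=O)N1Br | starting material
8 | 2-bromo-1-fluoro-3,5-di(propan-2-yloxy)benzene | Fc1cc(OC(C)C)cc(OC(C)C)c1Br | intermediate
9 | [2-fluoro-4,6-di(propan-2-yloxy)phenyl]lithium | [Li]c1c(F)cc(OC(C)C)cc1OC(C)C | intermediate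
10 | lithium (2R,3R)-4-[2-fluoro-4,6-di(propan-2-yloxy)phenyl]-3-methyl-4-oxobutan-2-olate | [Li]O[C@H](C)[C@@H](C)C(=O)c1c(F)cc(OC(C)C)cc1OC(C)C | intermediate
11 | (2R,3R)-2,3-dimethyl-5,7-di(propan-2-yloxy)chroman-4-one | C[C@H]1Oc2cc(OC(C)C)cc(OC(C)C)c2C(=O)[C@@H]1C | intermediate
12 | (2R,3R)-5-hydroxy-2,3-dimethyl-7-(propan-2-yloxy)chroman-4-one | C[C@H]1Oc2cc(OC(C)C)cc(O)c2C(=O)[C@@H]1C | intermediate
13 | ethyl propiolate | C#CC(=O)OCC | starting material
14 | (8R,9R)-8,9-dimethyl-5-(propan-2-yloxy)-8,9-dihydro-2H,10H-pyrano[2,3-f]chromene-2,10-dione | C[C@H]1Oc2cc(OC(C)C)c3ccc(=O)oc3c2C(=O)[C@@H]1C | intermediate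
15 | (8R,9R)-5-hydroxy-8,9-dimethyl-8,9-dihydro-2H,10H-pyrano[2,3-f]chromene-2,10-dione | C[C@H]1Oc2cc(O)c3ccc(=O)oc3c2C(=O)[C@@H]1C | intermediate
16 | phenylboronic acid | OB(O)c1ccccc1 | starting material
17 | (4S,8R,9R)-5-hydroxy-8,9-dimethyl-4-phenyl-3,4,8,9-tetrahydro-2H,10H-pyrano[2,3-f]chromene-2,10-dione | C[C@H]1Oc2cc(O)c3c(OC(=O)C[C@H]3c3ccccc3)c2C(=O)[C@@H]1C | intermediate
18 | N-iodosuccinimide | O=C1CCC(=O)N1I | starting material
19 | (4S,8R,9R)-5-hydroxy-6-iodo-8,9-dimethyl-4-phenyl-3,4,8,9-tetrahydro-2H,10H-pyrano[2,3-f]chromene-2,10-dione | C[C@H]1Oc2c(I)c(O)c3c(OC(=O)C[C@H]3c3ccccc3)c2C(=O)[C@@H]1C | intermediate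
20 | (S)-4-benzyloxazolidin-2-one | O=C1N[C@@H](Cc2ccccc2)CO1 | starting material
21 | 3-methylbut-2-enoyl chloride | CC(C)=CC(=O)Cl | starting material
22 | (S)-4-benzyl-3-(3-methylbut-2-enoyl)oxazolidin-2-one | CC(C)=CC(=O)N1[C@@H](Cc2ccccc2)COC1=O | intermediate
23 | 1-bromo-3-methylbut-2-ene (prenyl bromide) | CC(C)=CCBr | starting material
24 | (S)-4-benzyl-3-[(2S)-5-methyl-2-(prop-1-en-2-yl)hex-4-enoyl]oxazolidin-2-one | C=C(C)[C@H](CC=C(C)C)C(=O)N1[C@@H](Cc2ccccc2)COC1=O | intermediate
25 | (2S)-5-methyl-2-(prop-1-en-2-yl)hex-4-en-1-ol, (S)-lavandulol | C=C(C)[C@H](CC=C(C)C)CO | intermediate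
26 | iodine | II | starting material
27 | (3S)-3-(iodomethyl)-2,6-dimethylhepta-1,5-diene | C=C(C)[C@H](CC=C(C)C)CI | intermediate
28 | [(2S)-5-methyl-2-(prop-1-en-2-yl)hex-4-en-1-yl]zinc iodide | C=C(C)[C@H](CC=C(C)C)C[Zn]I | intermediate
29 | (4S,8R,9R)-5-hydroxy-8,9-dimethyl-6-[(2R)-5-methyl-2-(prop-1-en-2-yl)hex-4-en-1-yl]-4-phenyl-3,4,8,9-tetrahydro-2H,10H-pyrano[2,3-f]chromene-2,10-dione | C=C(C)[C@H](CC=C(C)C)Cc1c(O)c3c(OC(=O)C[C@H]3c3ccccc3)c2c1O[C@H](C)[C@@H](C)C2=O | intermediate
30 | 3-methylbut-2-en-1-yl acetate (prenyl acetate) | CC(C)=CCOC(C)=O | starting material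
31 | lithium hydroxide | [Li+].[OH-] | starting material
32 | (4S,6S,8R,9R)-8,9-dimethyl-6-[(2R)-5-methyl-2-(prop-1-en-2-yl)hex-4-en-1-yl]-6-(3-methylbut-2-en-1-yl)-4-phenyl-3,4,8,9-tetrahydro-2H-pyrano[2,3-f]chromene-2,5,10(6H)-trione | C=C(C)[C@H](CC=C(C)C)C[C@]1(CC=C(C)C)C(=O)C3=C(OC(=O)C[C@H]3c3ccccc3)C2=C1O[C@H](C)[C@@H](C)C2=O | intermediate
33 | (3S)-3-[(2R,3R,8S)-5-hydroxy-2,3-dimethyl-8-[(2R)-5-methyl-2-(prop-1-en-2-yl)hex-4-en-1-yl]-8-(3-methylbut-2-en-1-yl)-4,7-dioxo-2,3,7,8-tetrahydro-4H-chromen-6-yl]-3-phenylpropanoic acid | C=C(C)[C@H](CC=C(C)C)C[C@]1(CC=C(C)C)C(=O)C([C@@H](CC(=O)O)c2ccccc2)=C(O)C2=C1O[C@H](C)[C@@H](C)C2=O | target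

Total step count: 15. Longest linear sequence: 10 steps (steps 2 to 9, then 14 and 15).

Steps most likely to fail

Step 4. The aryllithium may act as a base and enolise the lactone instead of adding to it, it may lose lithium fluoride to an aryne if the acylation is slow, and the keto-alkoxide may undergo retro-aldol cleavage before the fluoride is displaced. The fallback sets out from 3 and 8 and returns at 11, replacing the strained acyl donor by an open-chain one with a stable tetrahedral adduct. Lactone 3 would be opened with N,O-dimethylhydroxylamine hydrochloride and AlMe3 to the Weinreb amide (2R,3R)-3-hydroxy-N-methoxy-N,2-dimethylbutanamide F1, which would be silylated (TBSCl, imidazole) to (2R,3R)-3-[(tert-butyldimethylsilyl)oxy]-N-methoxy-N,2-dimethylbutanamide F2. Aryllithium 9, made from 8 as before, would add once to F2 to give the ketone (2R,3R)-3-[(tert-butyldimethylsilyl)oxy]-1-[2-fluoro-4,6-di(propan-2-yloxy)phenyl]-2-methylbutan-1-one F3. Tetrabutylammonium fluoride in THF would then unmask the alkoxide, which closes onto the fluorine-bearing carbon to give 11.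

Step 8. Insertion of the electron-rich, peri-hydroxylated coumarin into the aryl–rhodium bond may be slower than protodeboronation, or facial discrimination may be eroded by the peri substituent. The fallback sets out from 12 and returns at 17, bringing the phenyl group in with the alkyne and setting C-4 by hydride delivery instead. Annulation of 12 with ethyl 3-phenylpropiolate under the conditions of step 6 would give (8R,9R)-8,9-dimethyl-4-phenyl-5-(propan-2-yloxy)-8,9-dihydro-2H,10H-pyrano[2,3-f]chromene-2,10-dione F4. Copper hydride asymmetric conjugate reduction (Cu(OAc)2, the DTBM-SEGPHOS enantiomer that gives the 4S product, diethoxymethylsilane, t-BuOH, toluene) would give (4S,8R,9R)-8,9-dimethyl-4-phenyl-5-(propan-2-yloxy)-3,4,8,9-tetrahydro-2H,10H-pyrano[2,3-f]chromene-2,10-dione F5; the doubly ortho-oxygenated chromanone ketone should be spared. BCl3 in CH2Cl2 at 0 °C would then give 17.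

Step 15. Facial selectivity at the new quaternary carbon may be poor because the existing stereocentres are remote, and O-prenylation or attack at the substituted allyl terminus may compete. The fallback sets out from 29 and returns at 32, replacing the π-allyl palladium pathway by an ion-pair-controlled alkylation. Prenyl bromide 23 with CsOH·H2O and N-(9-anthracenylmethyl)cinchonidinium bromide in toluene at −40 °C would alkylate the phenoxide within a chiral ion pair, and hydroxide treatment as in step 15 would follow; this fallback makes no new compound (F0).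

Further compounds
F1 | step 4 | (2R,3R)-3-hydroxy-N-methoxy-N,2-dimethylbutanamide | O[C@H](C)[C@@H](C)C(=O)N(C)OC
F2 | step 4 | (2R,3R)-3-[(tert-butyldimethylsilyl)oxy]-N-methoxy-N,2-dimethylbutanamide | CC(C)(C)[Si](C)(C)O[C@H](C)[C@@H](C)C(=O)N(C)OC
F3 | step 4 | (2R,3R)-3-[(tert-butyldimethylsilyl)oxy]-1-[2-fluoro-4,6-di(propan-2-yloxy)phenyl]-2-methylbutan-1-one | CC(C)(C)[Si](C)(C)O[C@H](C)[C@@H](C)C(=O)c1c(F)cc(OC(C)C)cc1OC(C)C
F4 | step 8 | (8R,9R)-8,9-dimethyl-4-phenyl-5-(propan-2-yloxy)-8,9-dihydro-2H,10H-pyrano[2,3-f]chromene-2,10-dione | C[C@H]1Oc2cc(OC(C)C)c3c(-c4ccccc4)cc(=O)oc3c2C(=O)[C@@H]1C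
F5 | step 8 | (4S,8R,9R)-8,9-dimethyl-4-phenyl-5-(propan-2-yloxy)-3,4,8,9-tetrahydro-2H,10H-pyrano[2,3-f]chromene-2,10-dione | C[C@H]1Oc2cc(OC(C)C)c3c(OC(=O)C[C@H]3c3ccccc3)c2C(=O)[C@@H]1C
F0 | step 15 | none | none
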